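**Plan**
1. Retrosynthesis cuts, in order: the O–Si bond of the tertiary carbinol; the sp2–sp3 bond between the chain methylidene carbon and the CH2CH2 arm of ring A (Negishi coupling); in ring A (the cyclohexane) the ring bond between carbinol carbon C1 and the methylidene-bearing carbon C6; in ring B (the 1,2-dioxane) the side-chain C=C (Wittig), O2–C3 (SN2), O1–C6 (epoxide perhydrolysis) and C3–Cα (crotylboration).
2. Forward: ring A is closed first, from an acyclic ketone carrying a terminal alkyne. Ring B is closed separately on a geranyl acetate chain and its C6 arm is extended to a 2-bromoalkene. The halves are joined at the chain methylidene carbon and the silyl ether is removed.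
3. Enabling feature: ring A is a 1-alkyl-2-methylidenecyclohexan-1-ol, so C1(O)–C6(=CH2) is the retron of a reductive ketone/terminal-alkyne coupling. The CMe2 carbon C2 leaves the ketone no enolisable hydrogen on the ring side and folds the tether for six-membered closure.
4. Stereochemistry: the carbinol centre comes from the chiral phosphine on nickel in the key step. C3 and Cα come from a tartrate-controlled anti-crotylboration, with inversion at C3 in the peroxide SN2. C6 comes from a Sharpless epoxidation, with inversion at C6 in the perhydrolysis.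

Key step: step 5

Remark: the facial sense of the P-chiral ligand on this ketone cannot be predicted with certainty; the (S)-ligand is written in step 5 and its antipode is taken if a test run shows the opposite sense.
Remark: the (R,R)-tartrate (E)-crotylboronate of step 11 is prepared beforehand from (E)-but-2-ene, B(OiPr)3 and (R,R)-diisopropyl tartrate and used as a toluene solution.

**Fragment A (ring A)**

Step 1
Reactants: 1 2-methylpropanenitrile; 2 (5-iodopent-1-yn-1-yl)trimethylsilane
Product: 3 2,2-dimethyl-7-(trimethylsilyl)hept-6-ynenitrile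
Conditions: LiN(iPr)2, THF, −78 °C; then 2, −78 °C → rt
Reagents that add atoms: none
Why: Alkylation of the lithiated nitrile (SN2 at a primary iodide) should build the quaternary gem-dimethyl carbon, the C-silyl group masking the acidic alkyne hydrogen.

Step 2
Reactants: 3 2,2-dimethyl-7-(trimethylsilyl)hept-6-ynenitrile
Product: 5 3,3-dimethyl-8-(trimethylsilyl)oct-7-yn-2-one, via N-magnesio ketimine 4 (not isolated)
Conditions: MeMgBr, CuBr (2 mol%), THF, reflux; then 1 M HCl, rt
Reagents that add atoms: methylmagnesium bromide, C[Mg]Br; water, O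
Why: Grignard addition to the nitrile should stop at the metallated ketimine, which acid hydrolysis converts into the methyl ketone.

Step 3
Reactants: 5 3,3-dimethyl-8-(trimethylsilyl)oct-7-yn-2-one
Product: 7 4,4-dimethyl-1-(triethylsilyloxy)-9-(trimethylsilyl)non-8-yn-3-one, via lithium aldolate 6 (not isolated)
Conditions: LiN(iPr)2, THF, −78 °C; CH2O (gas); then Et3SiCl, imidazole, −78 → 0 °C
Reagents that add atoms: formaldehyde, C=O; chlorotriethylsilane, CC[Si](CC)(CC)Cl
Why: A crossed aldol addition of the lithium enolate (only the methyl side can enolise) to formaldehyde, followed by O-silylation of the aldolate, should install the two-carbon arm as a protected β-hydroxy ketone.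

Step 4
Reactants: 7 4,4-dimethyl-1-(triethylsilyloxy)-9-(trimethylsilyl)non-8-yn-3-one
Product: 8 4,4-dimethyl-1-(triethylsilyloxy)non-8-yn-3-one
Conditions: K2CO3 (0.2 equiv), MeOH, 0 °C
Reagents that add atoms: none
Why: Carbonate-mediated protodesilylation of the alkynylsilane should free the terminal alkyne, the short contact at 0 °C sparing the triethylsilyl ether and avoiding β-elimination.

Step 5
Reactants: 8 4,4-dimethyl-1-(triethylsilyloxy)non-8-yn-3-one
Product: 9 triethyl({(1R)-2,2-dimethyl-6-methylidene-1-[2-(triethylsilyloxy)ethyl]cyclohexyl}oxy)silane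
Conditions: Ni(cod)2 (10 mol%), (S)-BI-DIME (12 mol%), Et3SiH (3 equiv), 1,4-dioxane, rt
Reagents that add atoms: triethylsilane, CC[SiH](CC)CC
Why: Zerovalent nickel carrying the P-chiral monophosphine binds the terminal alkyne and the ketone of 8 and couples them oxidatively to a five-membered oxanickelacycle, which forms the bond between the internal alkyne carbon and the carbonyl carbon; σ-bond metathesis of the Ni–O bond with Et3SiH then gives the tertiary silyl ether and an alkenylnickel hydride, and C–H reductive elimination releases the exocyclic CH2 and the catalyst. The closest known reaction type is the nickel/silane reductive cyclisation of alkynyl aldehydes and alkynyl ketones to 2-alkylidenecycloalkanols, which has enantioselective variants with P-chiral monophosphines. The cyclohexane ring closes in the 6-exo-dig mode, the internal alkyne carbon becoming ring carbon C6 and the terminal carbon the methylidene CH2. The only new stereocentre, the tertiary carbinol carbon C1, is set in the oxidative cyclisation by the ligand, which distinguishes the two ketone faces through the size difference between the quaternary CMe2 arm in the tether and the CH2CH2OSi arm. The step needs cyclisation to outrun hydrosilylation of the ketone or alkyne and oligomerisation of the terminal alkyne, which should be secured by the gem-dimethyl group (no enolisable hydrogen on the tether side, gem-dialkyl folding) and by the tether length (four atoms between carbonyl carbon and alkyne, so that only the six-membered exo closure is possible).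

Step 6
Reactants: 9 triethyl({(1R)-2,2-dimethyl-6-methylidene-1-[2-(triethylsilyloxy)ethyl]cyclohexyl}oxy)silane
Product: 10 2-[(1R)-2,2-dimethyl-6-methylidene-1-(triethylsilyloxy)cyclohexyl]ethan-1-ol
Conditions: PPTS (0.1 equiv), MeOH/CH2Cl2, 0 °C
Reagents that add atoms: none
Why: Acid-catalysed methanolysis should cleave the unhindered primary silyl ether much faster than the tertiary one flanked by two fully substituted carbons (selective desilylation).

Step 7
Reactants: 10 2-[(1R)-2,2-dimethyl-6-methylidene-1-(triethylsilyloxy)cyclohexyl]ethan-1-ol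
Product: 11 triethyl{[(1R)-1-(2-iodoethyl)-2,2-dimethyl-6-methylidenecyclohexyl]oxy}silane
Conditions: I2, PPh3, imidazole, CH2Cl2, 0 °C → rt
Reagents that add atoms: iodine, II
Why: Appel-type iodination should convert the primary alcohol into the iodide under buffered conditions that leave the tertiary allylic silyl ether and the alkene untouched.

**Phosphonium salt**

Step 8
Reactants: 12 3-bromobut-3-en-1-ol
Product: 13 2-bromo-4-iodobut-1-ene
Conditions: I2, PPh3, imidazole, CH2Cl2, 0 °C → rt
Reagents that add atoms: iodine, II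
Why: Appel-type iodination of the primary alcohol; the vinylic bromide is inert.

Step 9
Reactants: 13 2-bromo-4-iodobut-1-ene
Product: 14 (3-bromobut-3-en-1-yl)triphenylphosphonium iodide
Conditions: PPh3, MeCN, 80 °C
Reagents that add atoms: triphenylphosphine, c1ccc(cc1)P(c1ccccc1)c1ccccc1
Why: SN2 quaternisation of the phosphine at the primary iodide should give the Wittig salt, the vinylic bromide not reacting.

**Fragment B (ring B)**

Step 10
Reactants: 15 (2E)-3,7-dimethylocta-2,6-dien-1-yl acetate (geranyl acetate)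
Product: 16 (2E)-3-methyl-6-oxohex-2-en-1-yl acetate
Conditions: O3 (1.0 equiv), CH2Cl2/MeOH, −78 °C; then Me2S
Reagents that add atoms: ozone, [O-][O+]=O
Why: Ozonolysis with one equivalent of ozone should cleave the electron-rich 6,7-alkene chemoselectively, because the 2,3-alkene is deactivated by the allylic acetoxy group.

Step 11
Reactants: 16 (2E)-3-methyl-6-oxohex-2-en-1-yl acetate
Product: 18 (2E,6R,7S)-6-hydroxy-3,7-dimethylnona-2,8-dien-1-yl acetate, via borate ester 17 (not isolated)
Conditions: (R,R)-diisopropyl tartrate (E)-crotylboronate (1.5 equiv), 4 Å MS, toluene, −78 °C; then aq. NaHCO3, rt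
Reagents that add atoms: diisopropyl (4R,5R)-2-[(2E)-but-2-en-1-yl]-1,3,2-dioxaborolane-4,5-dicarboxylate, C/C=C/CB1O[C@@H](C(=O)OC(C)C)[C@H](C(=O)OC(C)C)O1
Why: Tartrate-controlled asymmetric crotylboration (Roush type) through a chair transition state should set both centres, the (E)-crotyl geometry giving the anti relationship and the (R,R)-tartrate directing attack to the Si face, so that the carbinol (later C3, to be inverted) is R and the methyl-bearing carbon (later Cα) is S; the vinyl group serves as a carboxyl surrogate that cannot trigger β-elimination.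

Step 12
Reactants: 18 (2E,6R,7S)-6-hydroxy-3,7-dimethylnona-2,8-dien-1-yl acetate
Product: 19 (2E,6R,7S)-6-(methanesulfonyloxy)-3,7-dimethylnona-2,8-dien-1-yl acetate
Conditions: MsCl, Et3N, CH2Cl2, 0 °C
Reagents that add atoms: methanesulfonyl chloride, CS(=O)(=O)Cl
Why: Sulfonylation of the only free hydroxyl group activates the later C3 for displacement with retention at this stage.

Step 13
Reactants: 19 (2E,6R,7S)-6-(methanesulfonyloxy)-3,7-dimethylnona-2,8-dien-1-yl acetate
Product: 20 (3S,4R,7E)-9-hydroxy-3,7-dimethylnona-1,7-dien-4-yl methanesulfonate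
Conditions: K2CO3, MeOH, 0 °C
Reagents that add atoms: none
Why: Mild transesterification should remove the acetate and free the allylic alcohol, the secondary mesylate being stable to carbonate in methanol at 0 °C.

Step 14
Reactants: 20 (3S,4R,7E)-9-hydroxy-3,7-dimethylnona-1,7-dien-4-yl methanesulfonate
Product: 21 (3S,4R)-6-[(2R,3R)-3-(hydroxymethyl)-2-methyloxiran-2-yl]-3-methylhex-1-en-4-yl methanesulfonate
Conditions: Ti(OiPr)4 (10 mol%), D-(−)-diethyl tartrate (12 mol%), t-BuOOH, 4 Å MS, CH2Cl2, −20 °C
Reagents that add atoms: tert-butyl hydroperoxide, CC(C)(C)OO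
Why: Sharpless asymmetric epoxidation of the geraniol-type allylic alcohol with D-(−)-tartrate should give the (2R,3R)-epoxide by reagent control, the remote stereocentres and the terminal vinyl group not interfering.

Step 15
Reactants: 21 (3S,4R)-6-[(2R,3R)-3-(hydroxymethyl)-2-methyloxiran-2-yl]-3-methylhex-1-en-4-yl methanesulfonate
Product: 22 (3S,4R,7S,8R)-7-hydroperoxy-8,9-dihydroxy-3,7-dimethylnon-1-en-4-yl methanesulfonate
Conditions: H2O2 (anhydrous, in Et2O), H3PMo12O40 (5 mol%), rt
Reagents that add atoms: hydrogen peroxide, OO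
Why: Molybdenum-catalysed perhydrolysis of the trisubstituted epoxide should open it at the tertiary carbon with inversion, which sets the C6 peroxy stereocentre and leaves a vicinal diol for later cleavage.

Step 16
Reactants: 22 (3S,4R,7S,8R)-7-hydroperoxy-8,9-dihydroxy-3,7-dimethylnon-1-en-4-yl methanesulfonate
Product: 23 (1R)-1-{(3S,6S)-6-[(2S)-but-3-en-2-yl]-3-methyl-1,2-dioxan-3-yl}ethane-1,2-diol
Conditions: Cs2CO3 (1.1 equiv), DMF, 0 °C → rt
Reagents that add atoms: none
Why: Intramolecular SN2 alkylation of the hydroperoxide anion (6-exo-tet) should displace the secondary mesylate with inversion and close the 1,2-dioxane with the C3 configuration of the target, carbonate deprotonating only the hydroperoxide among the hydroxyl groups.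

Step 17
Reactants: 23 (1R)-1-{(3S,6S)-6-[(2S)-but-3-en-2-yl]-3-methyl-1,2-dioxan-3-yl}ethane-1,2-diol
Product: 25 (2R)-2-{(3S,6S)-6-[(1R)-1,2-dihydroxyethyl]-6-methyl-1,2-dioxan-3-yl}propanoic acid, via dioxanyl propanal 24 (not isolated)
Conditions: O3, CH2Cl2/MeOH, −78 °C; Me2S; then NaClO2, NaH2PO4, 2-methylbut-2-ene, t-BuOH/H2O, 0 °C → rt
Reagents that add atoms: ozone, [O-][O+]=O; sodium chlorite, [Na+].[O-]Cl=O
Why: Ozonolysis of the only alkene followed directly by Pinnick oxidation should unmask the carboxyl group without base, so that Cα is not epimerised and the β-peroxide is not eliminated.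

Step 18
Reactants: 25 (2R)-2-{(3S,6S)-6-[(1R)-1,2-dihydroxyethyl]-6-methyl-1,2-dioxan-3-yl}propanoic acid
Product: 26 methyl (2R)-2-{(3S,6S)-6-[(1R)-1,2-dihydroxyethyl]-6-methyl-1,2-dioxan-3-yl}propanoate
Conditions: Me3SiCHN2, MeOH/toluene, 0 °C
Reagents that add atoms: (trimethylsilyl)diazomethane, C[Si](C)(C)C=[N+]=[N-]
Why: Esterification with the diazoalkane under neutral conditions should give the methyl ester without touching the peroxide or Cα.

Step 19
Reactants: 26 methyl (2R)-2-{(3S,6S)-6-[(1R)-1,2-dihydroxyethyl]-6-methyl-1,2-dioxan-3-yl}propanoate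
Product: 27 methyl (2R)-2-[(3S,6S)-6-formyl-6-methyl-1,2-dioxan-3-yl]propanoate
Conditions: NaIO4, THF/H2O, 0 °C → rt
Reagents that add atoms: none
Why: Periodate glycol cleavage should remove the extra carbinol carbon left by the epoxide opening and give the aldehyde on the quaternary C6, which has no α-hydrogen and cannot epimerise.

Step 20
Reactants: 27 methyl (2R)-2-[(3S,6S)-6-formyl-6-methyl-1,2-dioxan-3-yl]propanoate; 14 (3-bromobut-3-en-1-yl)triphenylphosphonium iodide
Product: 29 methyl (2R)-2-{(3S,6S)-6-[(1Z)-4-bromopenta-1,4-dien-1-yl]-6-methyl-1,2-dioxan-3-yl}propanoate, via phosphorus ylide 28 (not isolated)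
Conditions: 14, NaN(SiMe3)2 (0.98 equiv), THF, −78 °C; then 27, −78 → 0 °C
Reagents that add atoms: none
Why: Wittig olefination with the preformed non-stabilised ylide should add the three-carbon unit that carries the 2-bromoalkene, the aldehyde reacting far faster than the ester or the peroxide, and the alkene geometry being irrelevant.

Step 21
Reactants: 29 methyl (2R)-2-{(3S,6S)-6-[(1Z)-4-bromopenta-1,4-dien-1-yl]-6-methyl-1,2-dioxan-3-yl}propanoate
Product: 30 methyl (2R)-2-[(3S,6R)-6-(4-bromopent-4-en-1-yl)-6-methyl-1,2-dioxan-3-yl]propanoate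
Conditions: KO2CN=NCO2K, AcOH, CH2Cl2/MeOH, 0 °C → rt
Reagents that add atoms: none
Why: Diimide reduction should saturate the 1,2-disubstituted alkene while the O–O bond, the ester and the electron-poor bromoalkene stay intact.

**Union and end game**

Step 22
Reactants: 11 triethyl{[(1R)-1-(2-iodoethyl)-2,2-dimethyl-6-methylidenecyclohexyl]oxy}silane; 30 methyl (2R)-2-[(3S,6R)-6-(4-bromopent-4-en-1-yl)-6-methyl-1,2-dioxan-3-yl]propanoate
Product: 32 methyl (2R)-2-[(3S,6R)-6-{6-[(1R)-2,2-dimethyl-6-methylidene-1-(triethylsilyloxy)cyclohexyl]-4-methylidenehexyl}-6-methyl-1,2-dioxan-3-yl]propanoate, via alkylzinc iodide 31 (not isolated)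
Conditions: 11, Zn dust, LiCl, THF, 40 °C; solution decanted from excess Zn; then 30, PdCl2(dppf) (5 mol%), THF, rt
Reagents that add atoms: none
Why: Negishi sp3–sp2 cross-coupling of the primary alkylzinc iodide with the 2-bromoalkene should create the 1,1-disubstituted chain alkene without base, the alkylzinc being inert towards the ester and a poor reductant for the dialkyl peroxide.

Step 23
Reactants: 32 methyl (2R)-2-[(3S,6R)-6-{6-[(1R)-2,2-dimethyl-6-methylidene-1-(triethylsilyloxy)cyclohexyl]-4-methylidenehexyl}-6-methyl-1,2-dioxan-3-yl]propanoate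
Product: 33 methyl (2R)-2-[(3S,6R)-6-{6-[(1R)-1-hydroxy-2,2-dimethyl-6-methylidenecyclohexyl]-4-methylidenehexyl}-6-methyl-1,2-dioxan-3-yl]propanoate
Conditions: HF·pyridine, pyridine, THF, 0 °C → rt
Reagents that add atoms: none
Why: Fluoride-mediated cleavage of the tertiary silyl ether under buffered, non-basic conditions should free the tertiary allylic alcohol without opening the dioxane or ionising the carbinol.

**Compound list**
1 | 2-methylpropanenitrile | CC(C)C#N | starting material
2 | (5-iodopent-1-yn-1-yl)trimethylsilane | C[Si](C)(C)C#CCCCI | starting material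
3 | 2,2-dimethyl-7-(trimethylsilyl)hept-6-ynenitrile | C[Si](C)(C)C#CCCCC(C)(C)C#N | intermediate
4 | N-bromomagnesio 3,3-dimethyl-8-(trimethylsilyl)oct-7-yn-2-imine | CC(=N[Mg]Br)C(C)(C)CCCC#C[Si](C)(C)C | intermediate (not isolated)
5 | 3,3-dimethyl-8-(trimethylsilyl)oct-7-yn-2-one | CC(=O)C(C)(C)CCCC#C[Si](C)(C)C | intermediate
6 | lithium 4,4-dimethyl-3-oxo-9-(trimethylsilyl)non-8-yn-1-olate | [Li]OCCC(=O)C(C)(C)CCCC#C[Si](C)(C)C | intermediate (not isolated)
7 | 4,4-dimethyl-1-(triethylsilyloxy)-9-(trimethylsilyl)non-8-yn-3-one | CC[Si](CC)(CC)OCCC(=O)C(C)(C)CCCC#C[Si](C)(C)C | intermediate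
8 | 4,4-dimethyl-1-(triethylsilyloxy)non-8-yn-3-one | CC[Si](CC)(CC)OCCC(=O)C(C)(C)CCCC#C | intermediate
9 | triethyl({(1R)-2,2-dimethyl-6-methylidene-1-[2-(triethylsilyloxy)ethyl]cyclohexyl}oxy)silane | CC[Si](CC)(CC)OCC[C@]1(O[Si](CC)(CC)CC)C(=C)CCCC1(C)C | intermediate
10 | 2-[(1R)-2,2-dimethyl-6-methylidene-1-(triethylsilyloxy)cyclohexyl]ethan-1-ol | OCC[C@]1(O[Si](CC)(CC)CC)C(=C)CCCC1(C)C | intermediate
11 | triethyl{[(1R)-1-(2-iodoethyl)-2,2-dimethyl-6-methylidenecyclohexyl]oxy}silane | ICC[C@]1(O[Si](CC)(CC)CC)C(=C)CCCC1(C)C | intermediate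
12 | 3-bromobut-3-en-1-ol | OCCC(Br)=C | starting material
13 | 2-bromo-4-iodobut-1-ene | ICCC(Br)=C | intermediate
14 | (3-bromobut-3-en-1-yl)triphenylphosphonium iodide | [I-].C=C(Br)CC[P+](c1ccccc1)(c1ccccc1)c1ccccc1 | intermediate
15 | (2E)-3,7-dimethylocta-2,6-dien-1-yl acetate (geranyl acetate) | CC(C)=CCC/C(C)=C/COC(C)=O | starting material
16 | (2E)-3-methyl-6-oxohex-2-en-1-yl acetate | O=CCC/C(C)=C/COC(C)=O | intermediate
17 | diisopropyl (4R,5R)-2-{[(3S,4R,7E)-9-acetoxy-3,7-dimethylnona-1,7-dien-4-yl]oxy}-1,3,2-dioxaborolane-4,5-dicarboxylate | CC(=O)OC/C=C(\C)CC[C@@H](OB1O[C@@H](C(=O)OC(C)C)[C@H](C(=O)OC(C)C)O1)[C@@H](C)C=C | intermediate (not isolated)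
18 | (2E,6R,7S)-6-hydroxy-3,7-dimethylnona-2,8-dien-1-yl acetate | CC(=O)OC/C=C(\C)CC[C@@H](O)[C@@H](C)C=C | intermediate
19 | (2E,6R,7S)-6-(methanesulfonyloxy)-3,7-dimethylnona-2,8-dien-1-yl acetate | CC(=O)OC/C=C(\C)CC[C@@H](OS(C)(=O)=O)[C@@H](C)C=C | intermediate
20 | (3S,4R,7E)-9-hydroxy-3,7-dimethylnona-1,7-dien-4-yl methanesulfonate | OC/C=C(\C)CC[C@@H](OS(C)(=O)=O)[C@@H](C)C=C | intermediate
21 | (3S,4R)-6-[(2R,3R)-3-(hydroxymethyl)-2-methyloxiran-2-yl]-3-methylhex-1-en-4-yl methanesulfonate | OC[C@H]1O[C@]1(C)CC[C@@H](OS(C)(=O)=O)[C@@H](C)C=C | intermediate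
22 | (3S,4R,7S,8R)-7-hydroperoxy-8,9-dihydroxy-3,7-dimethylnon-1-en-4-yl methanesulfonate | OC[C@@H](O)[C@@](C)(OO)CC[C@@H](OS(C)(=O)=O)[C@@H](C)C=C | intermediate
23 | (1R)-1-{(3S,6S)-6-[(2S)-but-3-en-2-yl]-3-methyl-1,2-dioxan-3-yl}ethane-1,2-diol | OC[C@@H](O)[C@]1(C)CC[C@@H]([C@@H](C)C=C)OO1 | intermediate
24 | (2R)-2-{(3S,6S)-6-[(1R)-1,2-dihydroxyethyl]-6-methyl-1,2-dioxan-3-yl}propanal | OC[C@@H](O)[C@]1(C)CC[C@@H]([C@@H](C)C=O)OO1 | intermediate (not isolated)
25 | (2R)-2-{(3S,6S)-6-[(1R)-1,2-dihydroxyethyl]-6-methyl-1,2-dioxan-3-yl}propanoic acid | OC[C@@H](O)[C@]1(C)CC[C@@H]([C@@H](C)C(O)=O)OO1 | intermediate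
26 | methyl (2R)-2-{(3S,6S)-6-[(1R)-1,2-dihydroxyethyl]-6-methyl-1,2-dioxan-3-yl}propanoate | OC[C@@H](O)[C@]1(C)CC[C@@H]([C@@H](C)C(=O)OC)OO1 | intermediate
27 | methyl (2R)-2-[(3S,6S)-6-formyl-6-methyl-1,2-dioxan-3-yl]propanoate | O=C[C@]1(C)CC[C@@H]([C@@H](C)C(=O)OC)OO1 | intermediate
28 | (3-bromobut-3-en-1-ylidene)triphenylphosphorane | C=C(Br)CC=P(c1ccccc1)(c1ccccc1)c1ccccc1 | intermediate (not isolated)
29 | methyl (2R)-2-{(3S,6S)-6-[(1Z)-4-bromopenta-1,4-dien-1-yl]-6-methyl-1,2-dioxan-3-yl}propanoate | C=C(Br)C/C=C\[C@]1(C)CC[C@@H]([C@@H](C)C(=O)OC)OO1 | intermediate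
30 | methyl (2R)-2-[(3S,6R)-6-(4-bromopent-4-en-1-yl)-6-methyl-1,2-dioxan-3-yl]propanoate | C=C(Br)CCC[C@]1(C)CC[C@@H]([C@@H](C)C(=O)OC)OO1 | intermediate
31 | {2-[(1R)-2,2-dimethyl-6-methylidene-1-(triethylsilyloxy)cyclohexyl]ethyl}zinc iodide | I[Zn]CC[C@]1(O[Si](CC)(CC)CC)C(=C)CCCC1(C)C | intermediate (not isolated)
32 | methyl (2R)-2-[(3S,6R)-6-{6-[(1R)-2,2-dimethyl-6-methylidene-1-(triethylsilyloxy)cyclohexyl]-4-methylidenehexyl}-6-methyl-1,2-dioxan-3-yl]propanoate | C=C(CCC[C@]1(C)CC[C@@H]([C@@H](C)C(=O)OC)OO1)CC[C@]1(O[Si](CC)(CC)CC)C(=C)CCCC1(C)C | intermediate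
33 | methyl (2R)-2-[(3S,6R)-6-{6-[(1R)-1-hydroxy-2,2-dimethyl-6-methylidenecyclohexyl]-4-methylidenehexyl}-6-methyl-1,2-dioxan-3-yl]propanoate | C=C(CCC[C@]1(C)CC[C@@H]([C@@H](C)C(=O)OC)OO1)CC[C@]1(O)C(=C)CCCC1(C)C | target

**Step count and risks**
Total step count: 23 (steps 1–7 for ring A, 8–9 for the Wittig salt, 10–21 for ring B, 22–23 for union and deprotection).
Longest linear sequence: 14 steps (15 → 33, steps 10–23).
The crotylboration of step 11 is only moderately enantioselective with unbranched aldehydes. The minor enantiomeric series becomes a set of diastereomers after the second reagent-controlled step (step 14) and should be removed by chromatography at 23.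

Steps most likely to fail:

1. Step 5. The ligand may discriminate the two ketone faces poorly, or hydrosilylation of the hindered ketone or of the alkyne may outrun the oxidative cyclisation. Fallback, from 8: a ketyl–alkyne radical cyclisation (SmI2, HMPA, t-BuOH, THF, −78 → 0 °C; 6-exo-dig attack of the samarium ketyl on the alkyne, hydrogen abstraction by the vinyl radical) should give racemic 2,2-dimethyl-6-methylidene-1-[2-(triethylsilyloxy)ethyl]cyclohexan-1-ol F1. The enantiomers are separated by preparative chromatography on a chiral stationary phase to give (1R)-2,2-dimethyl-6-methylidene-1-[2-(triethylsilyloxy)ethyl]cyclohexan-1-ol F2. Silylation of the tertiary hydroxyl (Et3SiOTf, 2,6-lutidine, CH2Cl2, 0 °C) returns to the route at 9.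

2. Step 16. Elimination of the β-branched secondary mesylate, or O-alkylation by a neighbouring hydroxyl group, may compete with the peroxide ring closure. Fallback, from 16: Wittig reaction with methyl 2-(triphenylphosphoranylidene)propanoate should give methyl (2E,6E)-8-acetoxy-2,6-dimethylocta-2,6-dienoate F3. K2CO3 in MeOH gives methyl (2E,6E)-8-hydroxy-2,6-dimethylocta-2,6-dienoate F4. Sharpless epoxidation with D-(−)-diethyl tartrate gives methyl (2E)-5-[(2R,3R)-3-(hydroxymethyl)-2-methyloxiran-2-yl]-2-methylpent-2-enoate F5. Perhydrolysis (H2O2, H3PMo12O40, Et2O) gives methyl (2E,6S,7R)-6-hydroperoxy-7,8-dihydroxy-2,6-dimethyloct-2-enoate F6. Et2NH in CF3CH2OH then triggers an intramolecular peroxy-Michael addition to the enoate, which closes the dioxane and forms C3 and Cα under substrate control only. The diastereomer with the configuration of 26 is separated by chromatography, and the route is rejoined at 26. This fallback keeps the reagent-controlled C6 centre but gives up reagent control at C3 and Cα.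

3. Step 22. Low-valent metal species may cleave the O–O bond reductively, or transmetalation of the hindered alkylzinc may be sluggish. Fallback, from 11: iodine–lithium exchange (t-BuLi, 2 equiv, Et2O, −78 °C) and trapping with B-methoxy-9-borabicyclo[3.3.1]nonane should give lithium B-{2-[(1R)-2,2-dimethyl-6-methylidene-1-(triethylsilyloxy)cyclohexyl]ethyl}-B-methoxy-9-borabicyclo[3.3.1]nonan-9-uide F7. This is coupled with 30 in a B-alkyl Suzuki–Miyaura reaction (PdCl2(dppf), AsPh3, Cs2CO3, DMF/H2O, rt) to return to the route at 32. The fallback takes metallic zinc and the organozinc out of the peroxide-bearing step, at the price of a mildly basic medium.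

**Further compounds**
F1 | step 5 | racemic 2,2-dimethyl-6-methylidene-1-[2-(triethylsilyloxy)ethyl]cyclohexan-1-ol | CC[Si](CC)(CC)OCCC1(O)C(=C)CCCC1(C)C
F2 | step 5 | (1R)-2,2-dimethyl-6-methylidene-1-[2-(triethylsilyloxy)ethyl]cyclohexan-1-ol | CC[Si](CC)(CC)OCC[C@]1(O)C(=C)CCCC1(C)C
F3 | step 16 | methyl (2E,6E)-8-acetoxy-2,6-dimethylocta-2,6-dienoate | COC(=O)/C(C)=C/CC/C(C)=C/COC(C)=O
F4 | step 16 | methyl (2E,6E)-8-hydroxy-2,6-dimethylocta-2,6-dienoate | COC(=O)/C(C)=C/CC/C(C)=C/CO
F5 | step 16 | methyl (2E)-5-[(2R,3R)-3-(hydroxymethyl)-2-methyloxiran-2-yl]-2-methylpent-2-enoate | OC[C@H]1O[C@]1(C)CC/C=C(\C)C(=O)OC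
F6 | step 16 | methyl (2E,6S,7R)-6-hydroperoxy-7,8-dihydroxy-2,6-dimethyloct-2-enoate | OC[C@@H](O)[C@@](C)(OO)CC/C=C(\C)C(=O)OC
F7 | step 22 | lithium B-{2-[(1R)-2,2-dimethyl-6-methylidene-1-(triethylsilyloxy)cyclohexyl]ethyl}-B-methoxy-9-borabicyclo[3.3.1]nonan-9-uide | [Li+].CO[B-]1(CC[C@]2(O[Si](CC)(CC)CC)C(=C)CCCC2(C)C)C2CCCC1CCC2
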